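**Retrosynthetic overview**

- Target ⇒ free tetraol (dibenzoylation of O7 and O5 through a dibutylstannylene acetal) ⇒ C4/C5 acetonide carrying the C7 ester (acetal hydrolysis, ester reduction).
- C1–OMe cis to C6–OH ⇒ C1–C6 epoxide anti to the acetonide (zerovalent-palladium/BEt3 methanolysis, retention at C1) ⇒ dienoate acetonide (peracid epoxidation of C1=C6).
- Key disconnection: the cis C4–O and C5–O bonds. The feature used is that C7, C3, C4 and C5 are the carboxyl, ipso, ortho and meta carbons of a benzoate ester, so the cis C4/C5 diol is the ortho,meta cis-dihydrodiol that toluene dioxygenase makes from ethyl benzoate.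
- Ring order: the single six-membered carbocycle C1–C6 is the benzene ring of ethyl benzoate and is never built. Only a temporary dioxolane (step 2) and oxirane (step 3) are formed and opened again.

Key step: step 1

Remark: the ring is numbered C1(OMe)–C2=C3(C7H2OBz)–C4(OH)–C5(OBz)–C6(OH) throughout. The target is read as 4,5-cis, 5,6-trans, 1,6-cis, which is (3R,4R,5R,6R) in its systematic name.

**Route**

Step 1
Reactants: 1 ethyl benzoate
Product: 2 ethyl (5S,6R)-5,6-dihydroxycyclohexa-1,3-diene-1-carboxylate
Conditions: E. coli JM109(pDTG601) whole cells (IPTG-induced toluene dioxygenase), air, glucose-fed mineral medium, pH 7.0, 35 °C, ester fed in portions; centrifuge, EtOAc extraction at pH 7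
Reagents that add atoms: dioxygen, O=O
Why: Toluene dioxygenase is a non-heme iron dioxygenase with an iron–sulfur electron-transfer partner: O2 bound at the mononuclear iron centre is delivered, with two electrons from NADH recycled by the glucose-fed cells, as both oxygen atoms to one face of one arene bond, so the C4–O and C5–O bonds form suprafacially and a cis-dihydrodiol results. The closest known reaction type is the whole-cell cis-dihydroxylation of monosubstituted benzenes by this enzyme, a class that includes alkyl benzoates. No ring is closed; the six-membered carbocycle is the arene ring itself, now a 1,3-diene. Both new stereocentres (C4 and C5, cis) are controlled by the enzyme active site, which binds the arene in one orientation and exposes one enantiotopic face of the ortho,meta bond, so the (5S,6R) diol should form as one enantiomer. The step needs ortho,meta regioselectivity (not ipso,ortho or meta,para), and this is secured by the placement of the ester substituent in the substrate pocket next to the bond that is oxidised. Neutral pH and prompt cold extraction are chosen because the diene-diol can lose water to give phenols.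

Step 2
Reactants: 2 ethyl (5S,6R)-5,6-dihydroxycyclohexa-1,3-diene-1-carboxylate
Product: 3 ethyl (3aR,7aS)-2,2-dimethyl-3a,7a-dihydro-1,3-benzodioxole-4-carboxylate
Conditions: 2,2-dimethoxypropane, p-TsOH·H2O (cat.), acetone, 0 °C to rt; used at once
Reagents that add atoms: 2,2-dimethoxypropane, COC(C)(C)OC
Why: Acid-catalysed transketalisation of the cis-diol gives the cis-fused dioxolane without touching C4 or C5, and the short anhydrous reaction avoids dehydration of the diene-diol to a phenol.

Step 3
Reactants: 3 ethyl (3aR,7aS)-2,2-dimethyl-3a,7a-dihydro-1,3-benzodioxole-4-carboxylate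
Product: 4 ethyl (3aR,5aR,6aR,6bR)-2,2-dimethyl-3a,5a,6a,6b-tetrahydrooxireno[2',3':3,4]benzo[1,2-d][1,3]dioxole-4-carboxylate (C1–C6 epoxide anti to the acetonide)
Conditions: mCPBA (1.2 equiv), CH2Cl2, 0 °C to rt
Reagents that add atoms: mCPBA (3-chloroperoxybenzoic acid), OOC(=O)c1cccc(Cl)c1
Why: Prilezhaev epoxidation, in which the electrophilic peracid selects the γ,δ-alkene C1=C6 over the ester-deactivated C2=C3 and approaches from the face opposite the cis-fused acetonide, which sets C1 and C6 with the oxirane anti to the C4/C5 oxygens.

Step 4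
Reactants: 4 the anti vinyl epoxide, 5 methanol
Product: 6 ethyl (3aR,6R,7R,7aS)-7-hydroxy-6-methoxy-2,2-dimethyl-3a,6,7,7a-tetrahydro-1,3-benzodioxole-4-carboxylate
Conditions: Pd(PPh3)4 (5 mol %), BEt3 (20 mol %, 1 M in THF), MeOH (5 equiv), THF, rt
Reagents that add atoms: methanol, CO
Why: Borane-cocatalysed addition of an alcohol to a vinyl epoxide (allylic substitution of the Tsuji–Trost type): zerovalent palladium ionises the C1–O bond with inversion to a C1–C3 π-allyl complex, BEt3 binds the C6 alkoxide and passes methanol to the neighbouring terminus C1 on the face anti to palladium, and the two inversions sum to retention, so C1–OMe ends cis to C6–OH and anti to the acetonide while C2=C3 stays conjugated to the ester.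

Step 5
Reactants: 6 the methoxy alcohol ester
Product: 7 (3aS,4R,5R,7aR)-7-(hydroxymethyl)-5-methoxy-2,2-dimethyl-3a,4,5,7a-tetrahydro-1,3-benzodioxol-4-ol
Conditions: i-Bu2AlH (3.5 equiv), CH2Cl2, −78 to −20 °C; aq. KNaC4H4O6 work-up
Reagents that add atoms: none
Why: i-Bu2AlH 1,2-reduction of the α,β-unsaturated ester to the primary allylic alcohol C7–OH (the free C6–OH only consumes one hydride as an aluminium alkoxide), with the acetonide, the methyl ether and all four stereocentres untouched.

Step 6
Reactants: 7 the acetonide diol
Product: 8 (1S,2R,3R,6R)-4-(hydroxymethyl)-6-methoxycyclohex-4-ene-1,2,3-triol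
Conditions: AcOH/H2O (4:1), 45 °C; evaporate with toluene
Reagents that add atoms: none
Why: Acid-catalysed acetal hydrolysis frees the C4/C5 cis-diol, and aqueous acetic acid is mild enough that the allylic methyl ether and allylic alcohols should not ionise, so no stereocentre is affected.

Step 7
Reactants: 8 the tetraol, 9 benzoyl chloride
Product: 11 [(3R,4R,5R,6R)-5-(benzoyloxy)-4,6-dihydroxy-3-methoxycyclohex-1-en-1-yl]methyl benzoate (target), via dibutylstannylene acetal 10 (not isolated)
Conditions: Bu2SnO (1.1 equiv), MeOH, reflux, evaporate; then BzCl (2.1 equiv), 1,4-dioxane, 0 °C to rt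
Reagents that add atoms: benzoyl chloride, O=C(Cl)c1ccccc1
Why: Tin-acetal-directed acylation: tetraol 8 is the carbocyclic counterpart of a methyl α-galactopyranoside (C1–OMe as the anomeric group, O6 as O-2, equatorial O5 as O-3, pseudoaxial O4 as O-4, C7 as C-6), a class in which stannylene-mediated benzoylation gives the 3,6-dibenzoate, so the five-membered stannylene on the cis O4/O5 pair should acylate its equatorial oxygen O5 and the primary O7 should take the second benzoyl, with no stereocentre touched.

**Compound list**

1 | ethyl benzoate | CCOC(=O)c1ccccc1 | starting material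
2 | ethyl (5S,6R)-5,6-dihydroxycyclohexa-1,3-diene-1-carboxylate | C1=C(C(=O)OCC)[C@@H](O)[C@@H](O)C=C1 | intermediate
3 | ethyl (3aR,7aS)-2,2-dimethyl-3a,7a-dihydro-1,3-benzodioxole-4-carboxylate | CCOC(=O)C1=CC=C[C@@H]2OC(C)(C)O[C@H]12 | intermediate
4 | ethyl (3aR,5aR,6aR,6bR)-2,2-dimethyl-3a,5a,6a,6b-tetrahydrooxireno[2',3':3,4]benzo[1,2-d][1,3]dioxole-4-carboxylate (epoxide anti to acetonide) | CCOC(=O)C1=C[C@H]2O[C@H]2[C@@H]2OC(C)(C)O[C@H]12 | intermediate
5 | methanol | CO | starting material
6 | ethyl (3aR,6R,7R,7aS)-7-hydroxy-6-methoxy-2,2-dimethyl-3a,6,7,7a-tetrahydro-1,3-benzodioxole-4-carboxylate | CO[C@@H]1C=C(C(=O)OCC)[C@H]2OC(C)(C)O[C@H]2[C@@H]1O | intermediate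
7 | (3aS,4R,5R,7aR)-7-(hydroxymethyl)-5-methoxy-2,2-dimethyl-3a,4,5,7a-tetrahydro-1,3-benzodioxol-4-ol | CO[C@@H]1C=C(CO)[C@H]2OC(C)(C)O[C@H]2[C@@H]1O | intermediate
8 | (1S,2R,3R,6R)-4-(hydroxymethyl)-6-methoxycyclohex-4-ene-1,2,3-triol | CO[C@@H]1C=C(CO)[C@@H](O)[C@@H](O)[C@@H]1O | intermediate
9 | benzoyl chloride | O=C(Cl)c1ccccc1 | starting material
10 | O4,O5-dibutylstannylene acetal of 8 (2,2-dibutyl-1,3,2-dioxastannolane fused at C4/C5, other centres as in 8) | CO[C@@H]1C=C(CO)[C@H]2O[Sn](CCCC)(CCCC)O[C@H]2[C@@H]1O | intermediate (not isolated)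
11 | [(3R,4R,5R,6R)-5-(benzoyloxy)-4,6-dihydroxy-3-methoxycyclohex-1-en-1-yl]methyl benzoate | CO[C@@H]1C=C(COC(=O)c2ccccc2)[C@@H](O)[C@@H](OC(=O)c2ccccc2)[C@@H]1O | target

**Step count**

Total steps: 7. Longest linear sequence: 7 steps, from ethyl benzoate 1 to 11.

**Steps most likely to fail**

1. Step 7. The risk is loss of site selectivity among four hydroxyls: competing acylation of the equatorial O6 next to the pseudoaxial methoxy group, over-benzoylation, or benzoyl migration between O5 and its neighbours. The fallback replaces tin control by protecting-group control; it sets out from compound 7 and comes back at compound 11. With the acetonide still in place, BzCl (1.05 equiv) and pyridine in CH2Cl2 at −30 °C should acylate only the primary hydroxyl and give the 7-O-benzoate F1. Levulinic acid, DCC and catalytic DMAP then cap the remaining C6–OH as the 6-O-levulinate F2. Aqueous acetic acid at 45 °C removes the acetonide to give the 4,5-diol F3, in which only O4 and O5 are free. Benzoylation with BzCl and i-Pr2NEt under Me2SnCl2 catalysis should then take the equatorial O5 in preference to the pseudoaxial, flanked O4 and give the 5-O-benzoate F4. Hydrazine acetate in CH2Cl2/MeOH at rt removes the levulinate in the presence of both benzoates and delivers 11.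

2. Step 4. The risk is leakage of regio- or stereocontrol in the allylic substitution: attack at the ester-bearing terminus C3, Lewis-acid background opening with inversion to the C1 epimer, or slow ionisation on the acetonide face followed by β-hydride elimination and aromatisation. The fallback avoids both the epoxide and palladium; it sets out from compound 3 and comes back at compound 6. Catalytic OsO4 with NMO in acetone/water should dihydroxylate the electron-richer C1=C6 alkene from the face anti to the acetonide and give the cis-diol ethyl (3aR,6R,7R,7aS)-6,7-dihydroxy-2,2-dimethyl-3a,6,7,7a-tetrahydro-1,3-benzodioxole-4-carboxylate F5. Heating with Bu2SnO in toluene under water removal gives its O1,O6-dibutylstannylene acetal F6, which is not isolated. MeI and CsF in DMF should then methylate the allylic oxygen O1, by analogy with the 3-O-alkylation of shikimate esters through their stannylene acetals, to give 6.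

3. Step 1. The risk is low conversion and product loss: benzoate esters are turned over slowly, may be partly hydrolysed by host esterases, and the diene-diol can dehydrate to phenols during long fermentation or work-up. As step 1 opens the route there is no earlier numbered compound; the fallback sets out from commercial iodobenzene F7 in place of compound 1 and comes back at compound 3. The same whole cells should oxidise this well-accepted substrate to (1S,2S)-3-iodocyclohexa-3,5-diene-1,2-diol F8, with the same facial sense. 2,2-Dimethoxypropane and catalytic p-TsOH give the acetonide (3aS,7aS)-4-iodo-2,2-dimethyl-3a,7a-dihydro-1,3-benzodioxole F9. Alkoxycarbonylation of the vinyl iodide with Pd(OAc)2, PPh3, CO (1 atm) and NaOAc in EtOH at 40 °C then installs the ester carbon C7 and gives 3.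

**Further compounds**

F1 | step 7 | 7-O-benzoate of 7 (acetonide and C6–OH retained, stereocentres as in 7) | CO[C@@H]1C=C(COC(=O)c2ccccc2)[C@H]2OC(C)(C)O[C@H]2[C@@H]1O
F2 | step 7 | 6-O-levulinate of F1 | CO[C@@H]1C=C(COC(=O)c2ccccc2)[C@H]2OC(C)(C)O[C@H]2[C@@H]1OC(=O)CCC(C)=O
F3 | step 7 | 4,5-diol from F2 (7-O-benzoate, 6-O-levulinate) | CO[C@@H]1C=C(COC(=O)c2ccccc2)[C@@H](O)[C@@H](O)[C@@H]1OC(=O)CCC(C)=O
F4 | step 7 | 5-O-benzoate of F3 (6-O-levulinate of target 11) | CO[C@@H]1C=C(COC(=O)c2ccccc2)[C@@H](O)[C@@H](OC(=O)c2ccccc2)[C@@H]1OC(=O)CCC(C)=O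
F5 | step 4 | ethyl (3aR,6R,7R,7aS)-6,7-dihydroxy-2,2-dimethyl-3a,6,7,7a-tetrahydro-1,3-benzodioxole-4-carboxylate | O[C@@H]1C=C(C(=O)OCC)[C@H]2OC(C)(C)O[C@H]2[C@@H]1O
F6 | step 4 | O1,O6-dibutylstannylene acetal of F5 (not isolated) | CCCC[Sn]1(CCCC)O[C@@H]2C=C(C(=O)OCC)[C@H]3OC(C)(C)O[C@H]3[C@@H]2O1
F7 | step 1 | iodobenzene | Ic1ccccc1
F8 | step 1 | (1S,2S)-3-iodocyclohexa-3,5-diene-1,2-diol | C1=C(I)[C@@H](O)[C@@H](O)C=C1
F9 | step 1 | (3aS,7aS)-4-iodo-2,2-dimethyl-3a,7a-dihydro-1,3-benzodioxole | IC1=CC=C[C@@H]2OC(C)(C)O[C@H]12
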